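**Retrosynthetic overview**

1. The target (daucane numbering: C1 angular quaternary carbon with CH3-15, C2, C3, C4 carbinol with isopropyl, C5 ring-fusion CH, C6–C10 round the seven-membered ring, CH3-14 on C8; β = face of CH3-15) comes from a 4β-hydroxy-dauc-7-ene-6,9-dione by O4-directed reduction at C6, acylation of O6 and Luche reduction at C9.
2. The ene-dione comes from a tricyclic silyl dienol ether that already holds both carbocycles, by hydroboration of C9=C10, Saegusa–Ito oxidation at C6/C7/C8 and alcohol oxidation.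
3. That tricycle comes from an acyclic allene-diene by one gold-catalysed intramolecular (4+3) cycloaddition that makes C1–C5 and C8–C9. Ring order: a temporary dioxasiline ring first, then the cyclopentane and the cycloheptadiene in the same event.
4. The allene-diene comes from (S)-terpinen-4-ol (ozonolysis gives the C4 carbinol flanked by C6 as aldehyde and C1 as methyl ketone), (E)-1-bromopropene (C7, C8, C14) and ethynylmagnesium bromide (C9, C10). Both carbinol epimers of the propargylic carbonate converge on the one allene.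
5. Enabling feature: in the seven-membered ring, C5–C6(O)–C7–C8 is a masked 2-oxy-1,3-diene and C9–C10–C1 is a three-carbon unit with unsubstituted C10 (an allene, hence a metal-bound allyl cation). They are joined through C2–C3–C4 of the cyclopentane, and the 1,3-related O4 and O6 can be tied by one silicon atom into a ring that fixes the enol geometry and the face of C5.

Key step: step 7

Assumption: (S)-terpinen-4-ol (1) is taken as a commercial chiral-pool material of high enantiomeric purity; its carbinol carbon becomes C4 of the target without change.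
Remark: the γ-hydroxy ketones 2, 4 and 5 are drawn open-chain; they equilibrate with five-membered cyclic hemiketals, which does not affect the steps.

**Route**

Step 1
Reactants: 1 (S)-terpinen-4-ol
Product: 2 (3S)-3-hydroxy-6-oxo-3-(propan-2-yl)heptanal
Conditions: O3, CH2Cl2/MeOH, −78 °C; then Me2S, −78 → 25 °C
Reagents that add atoms: ozone, [O-][O+]=O
Why: Ozonolysis with reductive work-up (Criegee mechanism) cleaves the only C=C bond to the aldehyde (future C6) and the methyl ketone (future C1) and leaves the carbinol stereocentre (future C4) untouched.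

Step 2
Reactants: 2 (3S)-3-hydroxy-6-oxo-3-(propan-2-yl)heptanal; 3 (E)-1-bromoprop-1-ene
Product: 4 (5S,8E)-5,7-dihydroxy-5-(propan-2-yl)dec-8-en-2-one (both C7 epimers)
Conditions: CrCl2 (4 equiv), NiCl2 (2 mol%), DMF, 25 °C
Reagents that add atoms: none
Why: The Nozaki–Hiyama–Kishi alkenylation (divalent chromium, NiCl2 catalysis) adds to the aldehyde only, tolerates the methyl ketone and the free tertiary alcohol, and keeps the (E) geometry; the new carbinol centre is oxidised away in step 3.

Step 3
Reactants: 4 (5S,8E)-5,7-dihydroxy-5-(propan-2-yl)dec-8-en-2-one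
Product: 5 (5S,8E)-5-hydroxy-5-(propan-2-yl)dec-8-ene-2,7-dione
Conditions: MnO2 (excess), CH2Cl2, 25 °C
Reagents that add atoms: none
Why: MnO2 oxidises only the allylic secondary alcohol, which gives the (E)-propenyl ketone with C6 at the ketone level.

Step 4
Reactants: 5 (5S,8E)-5-hydroxy-5-(propan-2-yl)dec-8-ene-2,7-dione
Product: 6 4-[(4R)-4-(propan-2-yl)-2,2-di(propan-2-yl)-6-[(1E)-prop-1-en-1-yl]-4H-1,3,2-dioxasilin-4-yl]butan-2-one
Conditions: i-Pr2Si(OTf)2 (1.1 equiv), Et3N (3 equiv), CH2Cl2, −40 → 0 °C
Reagents that add atoms: diisopropylsilyl bis(trifluoromethanesulfonate), CC(C)[Si](OS(=O)(=O)C(F)(F)F)(OS(=O)(=O)C(F)(F)F)C(C)C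
Why: The silyl bis(triflate) silylates the tertiary alcohol and then O-silylates the neighbouring ketone, enolised toward C5 by Et3N (soft enolisation, six-membered ring closure), which protects O4, fixes the (Z) enol ether and leaves a cross-conjugated 2-silyloxy-1,3-diene.

Step 5
Reactants: 6 the dioxasilinyl butanone; 7 ethynylmagnesium bromide (HC≡CMgBr)
Product: 9 methyl 3-methyl-5-[(4R)-4-(propan-2-yl)-2,2-di(propan-2-yl)-6-[(1E)-prop-1-en-1-yl]-4H-1,3,2-dioxasilin-4-yl]pent-1-yn-3-yl carbonate (both carbinol epimers), via magnesium alkoxide 8 (not isolated)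
Conditions: 7 (1.5 equiv), THF, 0 °C; then ClCO2Me (2 equiv), 0 → 25 °C
Reagents that add atoms: methyl chloroformate, COC(Cl)=O
Why: 1,2-Addition of the alkynyl Grignard reagent to the only ketone and O-acylation of the alkoxide in the same flask; the epimer mixture at the new carbinol carbon converges in step 6.

Step 6
Reactants: 9 the tertiary propargylic methyl carbonate
Product: 10 (4R)-4-(3-methylpenta-3,4-dien-1-yl)-4-(propan-2-yl)-2,2-di(propan-2-yl)-6-[(1E)-prop-1-en-1-yl]-4H-1,3,2-dioxasiline
Conditions: Pd2(dba)3·CHCl3 (2.5 mol%), n-Bu3P (10 mol%), HCO2NH4 (3 equiv), THF, 40 °C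
Reagents that add atoms: none
Why: Palladium-catalysed formate hydrogenolysis of a propargylic carbonate: the zerovalent palladium complex Pd(n-Bu3P)n ionises the carbonate to an allenylpalladium species that takes hydride from formate and eliminates with SN2' transposition, so both epimers of 9 should give the same 1,1-disubstituted allene.

Step 7
Reactants: 10 the allene-diene
Product: 11 trans-fused cycloadduct: dauca-6,9-diene-4β,6-diol cyclic di(propan-2-yl)silylene derivative (1β-CH3, 5α-H, 8β-CH3; C6=C7 silyl enol ether, C9=C10 alkene)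
Conditions: [(t-Bu)2(o-biphenyl)PAu(NCMe)]SbF6 (5 mol%), 4 Å MS, CH2Cl2, −20 → 25 °C
Reagents that add atoms: none
Why: The cation (t-Bu)2(o-biphenyl)PAu+ (monovalent gold) binds the allene and turns C9–C10–C1 into a gold-bound allyl cation whose tertiary terminus C1 is attacked by C5, the diene terminus with the largest HOMO coefficient, while C9 bonds to C8 in a concerted but asynchronous (4+3) cycloaddition; the gold carbene left at C10 then takes a hydride from C9 (1,2-shift), which gives the C9=C10 alkene and returns the catalyst. The closest known reaction type is the gold- or platinum-catalysed intramolecular (4C+3C) cycloaddition of allene-tethered 1,3-dienes to trans-fused bicyclo[5.3.0]decadienes. The cyclopentane closes through the three-carbon tether C2–C3–C4 by bond C1–C5 (exo with respect to both π systems), and the cycloheptadiene closes as the (4+3) ring itself, completed by bond C8–C9. C5 is controlled by C4 through the dioxasiline ring, because only the face of C5 that carries the pseudo-axial CH2CH2 arm can be reached, so C6 ends cis to O4 and trans to the isopropyl group; C1 is controlled by the exo-like transition state in which the gold-bearing C10 points away from the diene, which should give the trans ring fusion; C8 follows from the (E)-propenyl geometry and is erased in step 9. The step needs (4+3) selectivity over ring contraction of the carbene (formal (4+2) product) and over closure at the oxygen-bearing C6, which the electron-rich biaryl(di-tert-butyl)phosphine ligand, the lack of hydrogen on C1 and the absence of a proton source should secure.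

Step 8
Reactants: 11 the tricyclic cycloadduct
Product: 13 9α-hydroxy derivative of 11 (C10 now CH2; silyl enol ether intact), via B-alkylborane 12 (not isolated)
Conditions: 9-BBN (2 equiv), THF, 50 °C; then NaBO3·4H2O, H2O, 25 °C
Reagents that add atoms: sodium perborate (oxygen on C9), [Na+].[Na+].O[B-]1(O)OO[B-](O)(O)OO1; 9-borabicyclo[3.3.1]nonane (boron of intermediate 12 only), [BH]1C2CCCC1CCC2
Why: Syn hydroboration by 9-BBN should prefer the cis-disubstituted C9=C10 alkene over the trisubstituted silyl enol ether and place boron on C9, away from the quaternary C1 and on the α face opposite both methyl groups; perborate oxidation with retention gives the 9α-alcohol, whose configuration is immaterial because C9 is oxidised in step 10.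

Step 9
Reactants: 13 the 9α-hydroxy silyl enol ether
Product: 15 4β,9α-dihydroxydauc-7-en-6-one, via silyl acetate 14 (not isolated)
Conditions: Pd(OAc)2 (1.2 equiv), MeCN, 40 °C; then HF·pyridine, THF, 0 °C
Reagents that add atoms: palladium diacetate (acetoxy group of intermediate 14 only), CC(=O)O[Pd]OC(C)=O
Why: Saegusa–Ito oxidation: silicon-to-palladium exchange gives the palladium enolate at C7, β-hydride elimination can only take H8, so the C7=C8 enone forms regiospecifically, and fluoride then removes the residual acetoxysilyl group from O4.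

Step 10
Reactants: 15 4β,9α-dihydroxydauc-7-en-6-one
Product: 16 4β-hydroxydauc-7-ene-6,9-dione
Conditions: MnO2 (excess), CH2Cl2, 25 °C
Reagents that add atoms: none
Why: MnO2 oxidation of the allylic secondary alcohol gives the ene-dione; the tertiary C4 alcohol cannot be oxidised.

Step 11
Reactants: 16 4β-hydroxydauc-7-ene-6,9-dione
Product: 17 4β,6α-dihydroxydauc-7-en-9-one
Conditions: Me4NBH(OAc)3 (5 equiv), MeCN/AcOH (1:1), −30 °C
Reagents that add atoms: none
Why: Evans–Saksena reduction: the 4β-hydroxyl exchanges onto boron and delivers hydride within a six-membered transition state to the β face of the C6 carbonyl, which should set 6α-OH (H6 β) and leave the undirected C9 carbonyl untouched.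

Step 12
Reactants: 17 4β,6α-dihydroxydauc-7-en-9-one; 18 4-acetoxy-3-methoxybenzoic acid
Product: 19 4β-hydroxy-9-oxodauc-7-en-6α-yl 4-acetoxy-3-methoxybenzoate
Conditions: DCC (1.5 equiv), DMAP (0.2 equiv), CH2Cl2, 0 → 25 °C
Reagents that add atoms: none
Why: Steglich esterification acylates the secondary allylic 6α-hydroxyl with retention; the tertiary C4 hydroxyl does not react and the phenol of the acid is masked as its acetate.

Step 13
Reactants: 19 the 9-oxo 6α-ester
Product: 21 (3R,3aS,4S,7R,8aR)-3,7-dihydroxy-6,8a-dimethyl-3-(propan-2-yl)-1,2,3,3a,4,7,8,8a-octahydroazulen-4-yl 4-hydroxy-3-methoxybenzoate (4β,9β-dihydroxydauc-7-en-6α-yl vanillate), via aryl acetate 20 (not isolated)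
Conditions: NaBH4, CeCl3·7H2O, MeOH, −78 °C; then K2CO3, MeOH, 0 °C
Reagents that add atoms: none
Why: Luche reduction should deliver hydride 1,2 to the C9 enone from the α face, opposite the angular C1 methyl group that shields the β face in a 1,3 relationship, which sets 9β-OH; the labile aryl acetate is then removed by methanolysis while the hindered secondary benzoate stays.

**Compound list**

1 | (S)-terpinen-4-ol, (1S)-4-methyl-1-(propan-2-yl)cyclohex-3-en-1-ol | CC1=CC[C@](O)(C(C)C)CC1 | starting material
2 | (3S)-3-hydroxy-6-oxo-3-(propan-2-yl)heptanal | O=CC[C@](O)(C(C)C)CCC(C)=O | intermediate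
3 | (E)-1-bromoprop-1-ene | C/C=C/Br | starting material
4 | (5S,8E)-5,7-dihydroxy-5-(propan-2-yl)dec-8-en-2-one (C7 epimers) | C/C=C/C(O)C[C@](O)(C(C)C)CCC(C)=O | intermediate
5 | (5S,8E)-5-hydroxy-5-(propan-2-yl)dec-8-ene-2,7-dione | C/C=C/C(=O)C[C@](O)(C(C)C)CCC(C)=O | intermediate
6 | 4-[(4R)-4-(propan-2-yl)-2,2-di(propan-2-yl)-6-[(1E)-prop-1-en-1-yl]-4H-1,3,2-dioxasilin-4-yl]butan-2-one | C/C=C/C1=C[C@](C(C)C)(CCC(C)=O)O[Si](C(C)C)(C(C)C)O1 | intermediate
7 | ethynylmagnesium bromide | C#C[Mg]Br | starting material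
8 | bromomagnesium alkoxide of the tertiary propargylic alcohol from 6 (carbinol epimers) | C/C=C/C1=C[C@](C(C)C)(CCC(C)(O[Mg]Br)C#C)O[Si](C(C)C)(C(C)C)O1 | intermediate
9 | methyl 3-methyl-5-[(4R)-4-(propan-2-yl)-2,2-di(propan-2-yl)-6-[(1E)-prop-1-en-1-yl]-4H-1,3,2-dioxasilin-4-yl]pent-1-yn-3-yl carbonate (carbinol epimers) | C/C=C/C1=C[C@](C(C)C)(CCC(C)(OC(=O)OC)C#C)O[Si](C(C)C)(C(C)C)O1 | intermediate
10 | (4R)-4-(3-methylpenta-3,4-dien-1-yl)-4-(propan-2-yl)-2,2-di(propan-2-yl)-6-[(1E)-prop-1-en-1-yl]-4H-1,3,2-dioxasiline | C/C=C/C1=C[C@](C(C)C)(CCC(C)=C=C)O[Si](C(C)C)(C(C)C)O1 | intermediate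
11 | dauca-6,9-diene-4β,6-diol cyclic di(propan-2-yl)silylene derivative (1β-CH3, 5α-H, 8β-CH3) | C[C@@H]1C=C[C@@]2(C)CC[C@]3(C(C)C)O[Si](C(C)C)(C(C)C)OC(=C1)[C@H]23 | intermediate
12 | 9α-(9-borabicyclo[3.3.1]nonan-9-yl) adduct of 11 | C[C@@H]1[C@@H](B4C5CCCC4CCC5)C[C@@]2(C)CC[C@]3(C(C)C)O[Si](C(C)C)(C(C)C)OC(=C1)[C@H]23 | intermediate
13 | dauc-6-ene-4β,6,9α-triol 4,6-cyclic di(propan-2-yl)silylene derivative (8β-CH3) | C[C@@H]1[C@@H](O)C[C@@]2(C)CC[C@]3(C(C)C)O[Si](C(C)C)(C(C)C)OC(=C1)[C@H]23 | intermediate
14 | 4β-[acetoxydi(propan-2-yl)silyl]oxy-9α-hydroxydauc-7-en-6-one | CC1=CC(=O)[C@H]2[C@](O[Si](OC(C)=O)(C(C)C)C(C)C)(C(C)C)CC[C@]2(C)C[C@@H]1O | intermediate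
15 | 4β,9α-dihydroxydauc-7-en-6-one | CC1=CC(=O)[C@H]2[C@](O)(C(C)C)CC[C@]2(C)C[C@@H]1O | intermediate
16 | 4β-hydroxydauc-7-ene-6,9-dione | CC1=CC(=O)[C@H]2[C@](O)(C(C)C)CC[C@]2(C)CC1=O | intermediate
17 | 4β,6α-dihydroxydauc-7-en-9-one | CC1=C[C@H](O)[C@H]2[C@](O)(C(C)C)CC[C@]2(C)CC1=O | intermediate
18 | 4-acetoxy-3-methoxybenzoic acid | CC(=O)Oc1ccc(cc1OC)C(O)=O | starting material
19 | 4β-hydroxy-9-oxodauc-7-en-6α-yl 4-acetoxy-3-methoxybenzoate | COc1cc(C(=O)O[C@H]2C=C(C)C(=O)C[C@@]3(C)CC[C@@](O)(C(C)C)[C@H]23)ccc1OC(C)=O | intermediate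
20 | 4β,9β-dihydroxydauc-7-en-6α-yl 4-acetoxy-3-methoxybenzoate | COc1cc(C(=O)O[C@H]2C=C(C)[C@H](O)C[C@@]3(C)CC[C@@](O)(C(C)C)[C@H]23)ccc1OC(C)=O | intermediate
21 | (3R,3aS,4S,7R,8aR)-3,7-dihydroxy-6,8a-dimethyl-3-(propan-2-yl)-1,2,3,3a,4,7,8,8a-octahydroazulen-4-yl 4-hydroxy-3-methoxybenzoate | COc1cc(C(=O)O[C@H]2C=C(C)[C@H](O)C[C@@]3(C)CC[C@@](O)(C(C)C)[C@H]23)ccc1O | target

**Step count and risks**

Total step count: 13. Longest linear sequence: 13 steps (from 1).

Steps most likely to fail:

Step 7. The electron-rich silyl dienol ether may divert the gold-bound allyl cation: the five-membered ring may close alone, or the second bond may form at the oxygen-bearing C6 or through the gold-bearing carbon (formal (3+2), (2+2) or (4+2) closure) instead of at C8. The fallback changes the four-carbon partner from a donor diene to a neutral acyloxy-type diene and changes how C6 is unmasked. It sets out from 10: TBAF/AcOH in THF removes the silylene to give (2E,6S)-6-hydroxy-9-methyl-6-(propan-2-yl)undeca-2,9,10-trien-4-one F1. Carbonyldiimidazole followed by DBU closes the cyclic enol carbonate (4R)-4-(3-methylpenta-3,4-dien-1-yl)-4-(propan-2-yl)-6-[(1E)-prop-1-en-1-yl]-4H-1,3-dioxin-2-one F2. The same gold-catalysed (4+3) cycloaddition should then give the carbonate-bridged dauca-6,9-diene F3. 9-BBN followed by NaOH/H2O2, which also hydrolyses the enol carbonate, should give 4β,9α-dihydroxy-daucan-6-one F4. IBX in DMSO at 70 °C oxidises the C9 alcohol and dehydrogenates the only position that carries both an α- and a β-hydrogen (C7–C8). The route is rejoined at 16.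

Step 8. The hindered C9=C10 alkene may be hydroborated too slowly, with poor regioselectivity between C9 and C10 or with competing attack on the silyl enol ether. The fallback reverses the order of events and brings in the C9 oxygen by radical hydration instead of hydroboration. It sets out from 11: Saegusa–Ito oxidation (Pd(OAc)2, MeCN) gives 4β-[acetoxydi(propan-2-yl)silyl]oxy-dauca-7,9-dien-6-one F5, and HF·pyridine frees 4β-hydroxydauca-7,9-dien-6-one F6. Mukaiyama hydration (Mn(dpm)3, PhSiH3, O2, i-PrOH; then P(OEt)3) should add hydrogen to the terminal C10 and oxygen to C9 of the dienone. This gives 15 together with its epimer 4β,9β-dihydroxydauc-7-en-6-one F7, and both are oxidised to 16 in step 10. The route is rejoined at 15.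

Step 11. Exchange of the hindered tertiary hydroxyl onto boron may be slow, so that undirected reduction of either carbonyl of the electrophilic ene-dione erodes the chemo- and stereoselectivity. The fallback replaces borohydride delivery by a covalent silicon tether. It sets out from 16: i-Pr2SiHCl with imidazole and DMAP gives 4β-[di(propan-2-yl)silyl]oxy-dauc-7-ene-6,9-dione F8. SnCl4-promoted intramolecular hydrosilylation of the C6 carbonyl (hydride from the β face, anti-1,3 sense) gives the 4β,6α-diol cyclic di(propan-2-yl)silylene acetal of dauc-7-en-9-one F9. HF·pyridine then releases the diol. The route is rejoined at 17.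

Further compounds
F1 | step 7 | (2E,6S)-6-hydroxy-9-methyl-6-(propan-2-yl)undeca-2,9,10-trien-4-one | C/C=C/C(=O)C[C@](O)(C(C)C)CCC(C)=C=C
F2 | step 7 | (4R)-4-(3-methylpenta-3,4-dien-1-yl)-4-(propan-2-yl)-6-[(1E)-prop-1-en-1-yl]-4H-1,3-dioxin-2-one | C/C=C/C1=C[C@](C(C)C)(CCC(C)=C=C)OC(=O)O1
F3 | step 7 | dauca-6,9-diene-4β,6-diol cyclic carbonate (1β-CH3, 5α-H, 8β-CH3) | C[C@@H]1C=C[C@@]2(C)CC[C@]3(C(C)C)OC(=O)OC(=C1)[C@H]23
F4 | step 7 | 4β,9α-dihydroxydaucan-6-one (8β-CH3) | C[C@H]1CC(=O)[C@H]2[C@](O)(C(C)C)CC[C@]2(C)C[C@@H]1O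
F5 | step 8 | 4β-[acetoxydi(propan-2-yl)silyl]oxy-dauca-7,9-dien-6-one | CC1=CC(=O)[C@H]2[C@](O[Si](OC(C)=O)(C(C)C)C(C)C)(C(C)C)CC[C@]2(C)C=C1
F6 | step 8 | 4β-hydroxydauca-7,9-dien-6-one | CC1=CC(=O)[C@H]2[C@](O)(C(C)C)CC[C@]2(C)C=C1
F7 | step 8 | 4β,9β-dihydroxydauc-7-en-6-one | CC1=CC(=O)[C@H]2[C@](O)(C(C)C)CC[C@]2(C)C[C@H]1O
F8 | step 11 | 4β-[di(propan-2-yl)silyl]oxy-dauc-7-ene-6,9-dione | CC1=CC(=O)[C@H]2[C@](O[SiH](C(C)C)C(C)C)(C(C)C)CC[C@]2(C)CC1=O
F9 | step 11 | 4β,6α-dihydroxydauc-7-en-9-one cyclic di(propan-2-yl)silylene acetal | CC1=C[C@@H]2O[Si](C(C)C)(C(C)C)O[C@@]3(C(C)C)CC[C@](C)(CC1=O)[C@@H]23
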